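Early in Wednesday's run, the very flask now asked about, the product total rises by 18 percentage points between 0.625 d and 1.25 d, yet it rises less, by 12 points, over the next stretch, which is twice as long.

- Wednesday's: left-handed substrate 0.050 M; right-handed substrate 0.050 M; partner 0.125 M (fed, over 10 h); catalyst 5.5 mM; added ligand 5.4 mM; the very flask that is asked about, followed so far
- flask: left-handed substrate 0.050 M; partner 0.125 M (fed, over 10 h); catalyst 5.5 mM; added ligand 5.4 mM; right-handed substrate 0.050 M; time 8.0 d

Wednesday's run (percent of the left-handed substrate and right-handed substrate together charged)

| time / d | left-handed product / % | right-handed product / % |
|---|---|---|
| 0.208 | 4.1 | 1.5 |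
| 0.333 | 11.2 | 6.7 |
| 0.625 | 23.5 | 14.9 |
| 1.25 | 34.4 | 22.4 |
| 2.50 | 41.7 | 27.0 |

(readings scatter by 0.5 percentage points)

- catalyst is single-handed; left-handed substrate and right-handed substrate are mirror images of each other, charged as a racemate, each of them at the stated concentration
- steps under discussion: partner + catalyst + left-handed substrate -> catalyst + left-handed product; partner + catalyst + right-handed substrate -> catalyst + right-handed product; left-handed substrate <-> right-handed substrate; catalyst + added ligand <-> idle complex; partner -> decomposed reagent; partner <-> dormant form
- an excess is below zero if the other one leads

1. left-handed product and right-handed product together, in percent of the left-handed substrate and right-handed substrate charged together, at 8.0 d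
2. excess of left-handed product over right-handed product in the product at 8.0 d
3. whether the exchange between left-handed substrate and right-handed substrate keeps pace with the reaction: how far the product's excess at 8.0 d gets from its value without exchange to its value with instant exchange (above 80% keeps pace, below 20% hardly takes part, else lags behind)

What does a product cost? One partner, by the steps under discussion. But partner can also pass into decomposed reagent or dormant form, so a charge of 0.125 M, larger than the 0.100 M of both substrates, is no assured surplus.

What number follows that? At 2.50 d the run has made product equal to 0.550 of the partner charged. I call this the partner yield, product formed per partner charged.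

Can it be carried to 8.0 d? By hand, yes. The last doubling of time gained 0.647 of what the doubling before it gained. If that ratio holds, and the stretch to 8.0 d takes its logarithmic share of the following doubling, I reckon a yield of 79.8%, which is a partner yield of 0.638.

Where is that weak? The ratio rests on 6 readings, each scattering by 0.5 points, and it contains no mechanism.

The forecast says 72.5%, 21.5% and lags behind, on the ground that “Total product stops growing because the partner is lost”. My yield figure stands above its 72.5%; for the excess and the pace I reckon nothing of my own.

The flask gives 79.0%, an excess of 20.4%, and an exchange that lags behind, getting 50% of the way.

    partner + catalyst + left-handed substrate → catalyst + left-handed product (k = 196 M⁻² h⁻¹)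
    partner + catalyst + right-handed substrate → catalyst + right-handed product (k = 109 M⁻² h⁻¹)
    left-handed substrate ⇌ right-handed substrate (k = 0.0172 h⁻¹)
    catalyst + added ligand ⇌ idle complex, settled at all times (K = 131 M⁻¹)
    partner → decomposed reagent (k = 0.0137 h⁻¹)
    partner ⇌ dormant form (K = 0.833, k = 0.0155 h⁻¹)

In this flask the partner yield at 8.0 d is 0.632. The neighbouring flask is charged with 0.031 M of partner, all else held. Carrying 0.638 over to it gives 19.8%, but that flask stores 23.7%, a partner yield of 0.766, higher than the reckoned one. Partner is its limiting reagent: 0.53% of its charge remains at 8.00 d, while 76% of the left-handed substrate charged is still there.

(The runs were computed from invented constants, noise included.)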